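**Retrosynthetic overview**

- The route rests on rings A and B of the labdane: a trans-fused decalin whose quaternary C4 and C10, the C5 hydrogen, the C3 oxygen and the axial 4β-oxymethyl carbon C19 map atom for atom onto one geranylgeranyl chain folded chair–chair, C19 being the (Z)-substituent of a terminal C3–C4 epoxide.
- Key disconnection: C4–C5 and C9–C10, made in one Lewis-acid-induced cationic cascade from epoxy trienoate 19; ring A closes first, ring B second, giving the Δ7 alcohol 20.
- Before: geranylgeraniol is cut back to the trisnor aldehyde 6, rebuilt to the (Z)-hydroxymethyl terminus (β-oxido ylide), epoxidised (Sharpless) and oxidised at C15 to an allyl ester.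
- After: C3 is inverted through the ketone, C3–O and C19–O are acylated, C6 is oxidised to the 7-en-6-one, a dienol acetate/borohydride reductive deconjugation sets C8=C9 and the 6β-hydroxyl, and deallylation frees the C15 acid.

Key step: step 12

Remark on numbering: labdane numbering (C1–C20) is used for the bicycles and for the corresponding carbons of the open-chain precursors; α/β refer to the usual orientation with the C10 methyl (C20) β.

Remark on the chemistry: the C15 carboxyl is carried as its allyl ester from step 11 on, because it must be unmasked last beside two isovalerates, which rules out saponification; it deactivates C13=C14 in the cyclisation as any ester would.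

Remark on the chemistry: the 8-en-6-one is assumed to return to the conjugated 7-en-6-one under base, so it is generated and reduced in one flask (step 19) and all base-requiring operations come before it.

**Step 1**
Reactants: 1 (2E,6E,10E)-geranylgeraniol; 2 4-methoxybenzyl chloride
Product: 3 1-methoxy-4-({[(2E,6E,10E)-3,7,11,15-tetramethylhexadeca-2,6,10,14-tetraen-1-yl]oxy}methyl)benzene
Conditions: NaH, 4-MeOC6H4CH2Cl, Bu4NI (cat.), THF/DMF, 0 °C to rt
Reagents that add atoms: 4-methoxybenzyl chloride (2), COc1ccc(CCl)cc1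
Why: Williamson ether synthesis: the allylic alkoxide displaces the benzylic chloride, and the PMB ether shields C15–O through the organolithium chemistry of step 5 yet can later be removed oxidatively beside a silyl ether and an epoxide.

**Step 2**
Reactants: 3 geranylgeranyl PMB ether
Product: 4 (6E,10E,14E)-3-bromo-16-[(4-methoxybenzyl)oxy]-2,6,10,14-tetramethylhexadeca-6,10,14-trien-2-ol (racemic at C3)
Conditions: NBS (1.1 equiv), THF/H2O, 0 °C
Reagents that add atoms: N-bromosuccinimide, O=C1CCC(=O)N1Br; water, O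
Why: Terminal-selective bromohydrin formation: in aqueous THF the polyene coils so that NBS reaches mainly the terminal trisubstituted alkene, and water opens the bromonium ion at the tertiary carbon (Markovnikov); the new centre is racemic and is excised in step 4.

**Step 3**
Reactants: 4 terminal bromohydrin
Product: 5 2,2-dimethyl-3-{(3E,7E,11E)-13-[(4-methoxybenzyl)oxy]-3,7,11-trimethyltrideca-3,7,11-trien-1-yl}oxirane (racemic)
Conditions: K2CO3, MeOH, rt
Reagents that add atoms: none
Why: Intramolecular Williamson reaction: the tertiary alkoxide displaces the neighbouring secondary bromide (SN2) to close the epoxide, and no other group is base-sensitive.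

**Step 4**
Reactants: 5 terminal epoxide
Product: 6 (4E,8E,12E)-14-[(4-methoxybenzyl)oxy]-4,8,12-trimethyltetradeca-4,8,12-trienal
Conditions: H5IO6, THF/Et2O, 0 °C
Reagents that add atoms: none
Why: Periodic acid hydrates the epoxide and cleaves the resulting glycol in the same flask (Malaprade cleavage), removing the three terminal carbons as acetone and leaving the aldehyde carbon that becomes C3; the ether and the trisubstituted alkenes are inert to cold periodic acid.

**Step 5**
Reactants: 6 trisnor aldehyde; 7 ethyltriphenylphosphonium bromide; 8 paraformaldehyde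
Product: 11 (2Z,6E,10E,14E)-16-[(4-methoxybenzyl)oxy]-2,6,10,14-tetramethylhexadeca-2,6,10,14-tetraen-1-ol, via lithium betaine 9 (not isolated), via β-oxido ylide 10 (not isolated)
Conditions: EtPPh3Br, n-BuLi, THF, 0 °C; 6, −78 °C; s-BuLi, −78 to −30 °C; (CH2O)n, −30 °C to rt; H2O
Reagents that add atoms: ethyltriphenylphosphonium bromide (7), CC[P+](c1ccccc1)(c1ccccc1)c1ccccc1.[Br-]; formaldehyde from paraformaldehyde (8), C=O
Why: Wittig reaction in its β-oxido ylide variant (SCOOPY hydroxymethylation): the lithiated betaine is attacked at carbon by formaldehyde, Ph3P=O then leaves with the oxygen of aldehyde 6, and the hydroxymethyl group ends cis to the chain, so the (Z)-2-methyl allylic alcohol should result, which fixes the later C19/C18 assignment.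

**Step 6**
Reactants: 11 (Z)-allylic alcohol
Product: 12 [(2R,3S)-3-{(3E,7E,11E)-13-[(4-methoxybenzyl)oxy]-3,7,11-trimethyltrideca-3,7,11-trien-1-yl}-2-methyloxiran-2-yl]methanol
Conditions: Ti(OiPr)4, D-(−)-diisopropyl tartrate, t-BuOOH, 4 Å MS, CH2Cl2, −20 °C
Reagents that add atoms: tert-butyl hydroperoxide, CC(C)(C)OO
Why: Katsuki–Sharpless asymmetric epoxidation of the only allylic alcohol in the molecule: with D-(−)-tartrate the oxygen is delivered to the face that gives the (2R,3S)-epoxy alcohol, and the cis relation of CH2OH and chain is carried over from the (Z)-alkene, so the future C3 (S) and C4 centres are set here.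

**Step 7**
Reactants: 12 epoxy alcohol; 13 tert-butyl(chloro)diphenylsilane
Product: 14 tert-butyl{[(2R,3S)-3-{(3E,7E,11E)-13-[(4-methoxybenzyl)oxy]-3,7,11-trimethyltrideca-3,7,11-trien-1-yl}-2-methyloxiran-2-yl]methoxy}diphenylsilane
Conditions: t-BuPh2SiCl, imidazole, DMF, rt
Reagents that add atoms: tert-butyl(chloro)diphenylsilane (13), CC(C)(C)[Si](Cl)(c1ccccc1)c1ccccc1
Why: Imidazole-promoted silylation of the primary alcohol; the bulky, weakly Lewis-basic silyl ether cannot open the epoxide as a neighbouring group and leaves the epoxide oxygen as the preferred site for MeAlCl2 in step 12.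

**Step 8**
Reactants: 14 silylated epoxide PMB ether
Product: 15 (2E,6E,10E)-13-[(2S,3R)-3-{[(tert-butyldiphenylsilyl)oxy]methyl}-3-methyloxiran-2-yl]-3,7,11-trimethyltrideca-2,6,10-trien-1-ol
Conditions: DDQ, CH2Cl2/pH 7 phosphate buffer, 0 °C
Reagents that add atoms: none
Why: Oxidative PMB cleavage: DDQ abstracts hydride from the electron-rich benzylic position and water hydrolyses the oxocarbenium ion, conditions under which the buffered epoxide, the silyl ether and the alkenes should be stable.

**Step 9**
Reactants: 15 allylic alcohol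
Product: 16 (2E,6E,10E)-13-[(2S,3R)-3-{[(tert-butyldiphenylsilyl)oxy]methyl}-3-methyloxiran-2-yl]-3,7,11-trimethyltrideca-2,6,10-trienal
Conditions: MnO2, CH2Cl2, rt
Reagents that add atoms: none
Why: MnO2 oxidises allylic alcohols selectively and without (E)/(Z) isomerisation, so only C15 is oxidised.

**Step 10**
Reactants: 16 enal
Product: 17 (2E,6E,10E)-13-[(2S,3R)-3-{[(tert-butyldiphenylsilyl)oxy]methyl}-3-methyloxiran-2-yl]-3,7,11-trimethyltrideca-2,6,10-trienoic acid
Conditions: NaClO2, NaH2PO4, 2-methyl-2-butene, t-BuOH/H2O, 0 °C to rt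
Reagents that add atoms: sodium chlorite, [Na+].[O-]Cl=O
Why: Pinnick oxidation of the enal to the acid; 2-methyl-2-butene scavenges hypochlorous acid so that the trisubstituted alkenes are not chlorinated, and the buffered medium (pH about 4) spares the epoxide.

**Step 11**
Reactants: 17 acid; 18 allyl bromide
Product: 19 allyl (2E,6E,10E)-13-[(2S,3R)-3-{[(tert-butyldiphenylsilyl)oxy]methyl}-3-methyloxiran-2-yl]-3,7,11-trimethyltrideca-2,6,10-trienoate
Conditions: allyl bromide, K2CO3, DMF, rt
Reagents that add atoms: allyl bromide (18), C=CCBr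
Why: SN2 O-alkylation of the carboxylate gives the allyl ester, which should be inert to every later step and is removable at the end under neutral conditions.

**Step 12**
Reactants: 19 epoxy trienoate
Product: 20 allyl 19-[(tert-butyldiphenylsilyl)oxy]-3β-hydroxylabda-7,13E-dien-15-oate
Conditions: MeAlCl2 (2.5 equiv), CH2Cl2, −78 °C; then H2O
Reagents that add atoms: none
Why: MeAlCl2 binds the epoxide oxygen (a second equivalent sits on the ester carbonyl), the C5=C10 π bond opens the activated epoxide at the fully substituted C4 with inversion (ring A, 6-endo-trig at the alkene, the breaking C4–O bond exocyclic to the new ring), the C10 cation is captured by C8=C9 (ring B, 6-endo-trig), and the C8 cation loses the axial 7α proton to give the Δ7 alkene. The closest known reaction type is the MeAlCl2-promoted epoxy-polyene bicyclisation of terminal epoxides of farnesyl and geranylgeranyl derivatives. C3 is carried over unchanged from the (S)-epoxide carbon and ends equatorial (3β-OH), while C4 is set by backside attack, so the (Z)-silyloxymethyl group becomes the axial 4β-C19 and the methyl group the equatorial C18. C5 and C10 are set by antiperiplanar addition across the (E)-C5=C10 alkene in a chair (5α-H, 10β-CH3, trans fusion) and C9 by anti addition across the (E)-C8=C9 alkene in the second chair (9α-H, equatorial side chain), all relayed from the epoxide through the chair–chair fold. The step needs the cascade to stop at the bicycle and to end regioselectively: the conjugated, aluminium-complexed C13=C14 ester alkene is too electron-poor to attack the C8 cation, and loss of the ring proton at C7 should be favoured over loss from C17, any 8(17) isomer being removed on AgNO3–silica.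

**Step 13**
Reactants: 20 3β-alcohol
Product: 21 allyl 19-[(tert-butyldiphenylsilyl)oxy]-3-oxolabda-7,13E-dien-15-oate
Conditions: Dess–Martin periodinane, CH2Cl2, rt
Reagents that add atoms: none
Why: Dess–Martin oxidation of the secondary alcohol to the C3 ketone under neutral conditions; this erases the C3 centre in preparation for its inversion.

**Step 14**
Reactants: 21 3-ketone
Product: 22 allyl 19-[(tert-butyldiphenylsilyl)oxy]-3α-hydroxylabda-7,13E-dien-15-oate
Conditions: LiBH(s-Bu)3 (L-Selectride), THF, −78 °C; then H2O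
Reagents that add atoms: none
Why: Bulky-hydride reduction: LiBH(s-Bu)3 attacks the C3 ketone along the equatorial trajectory (the axial α-face approach is blocked for so large a reagent by the axial hydrogens on C1 and C5), so the axial 3α-alcohol should form, and the β,β-disubstituted enoate is not reduced at −78 °C.

**Step 15**
Reactants: 22 3α-alcohol silyl ether
Product: 23 allyl 3α,19-dihydroxylabda-7,13E-dien-15-oate
Conditions: Bu4NF, THF, rt to 45 °C
Reagents that add atoms: none
Why: Fluoride-induced desilylation driven by the Si–F bond; the esters, the alkenes and the secondary alcohol are unaffected.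

**Step 16**
Reactants: 23 diol; 24 isovaleric anhydride
Product: 25 allyl 3α,19-bis(3-methylbutanoyloxy)labda-7,13E-dien-15-oate
Conditions: (i-BuCO)2O, DMAP, pyridine, CH2Cl2, rt to 40 °C
Reagents that add atoms: isovaleric anhydride (24), CC(C)CC(=O)OC(=O)CC(C)C
Why: DMAP-catalysed acylation (nucleophilic catalysis through the N-acylpyridinium ion) esterifies both the neopentyl primary C19 hydroxyl and the hindered axial C3 hydroxyl when excess anhydride and gentle warming are used.

**Step 17**
Reactants: 25 bis-isovalerate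
Product: 26 allyl 3α,19-bis(3-methylbutanoyloxy)-6-oxolabda-7,13E-dien-15-oate
Conditions: CrO3, 3,5-dimethylpyrazole, CH2Cl2, −20 °C
Reagents that add atoms: chromium trioxide, O=[Cr](=O)=O
Why: Allylic oxidation with the CrO3–3,5-dimethylpyrazole complex, a reaction known to convert Δ7 alkenes of steroids and drimanes into 7-en-6-ones: C6 is the only allylic methylene of the electron-rich ring alkene, whereas the tertiary C9–H, the C17 methyl group and the positions next to the electron-poor enoate and allyl ester alkenes should react much more slowly.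

**Step 18**
Reactants: 26 7-en-6-one; 27 isopropenyl acetate
Product: 28 allyl 6-acetoxy-3α,19-bis(3-methylbutanoyloxy)labda-6,8,13E-trien-15-oate
Conditions: isopropenyl acetate, TsOH·H2O (cat.), 95 °C, acetone distilled off
Reagents that add atoms: isopropenyl acetate (27), CC(=C)OC(C)=O
Why: Acid-catalysed enol acetylation under thermodynamic control, as in the conversion of steroidal 4-en-3-ones into 3,5-dienyl acetates: the extended 6,8-dienyl acetate with the fully substituted C8=C9 bond should be preferred over the cross-conjugated Δ5 enol (C5 lies between two quaternary carbons) and over the exocyclic 8(17) isomer, and the C9 centre is deliberately erased.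

**Step 19**
Reactants: 28 dienol acetate
Product: 30 allyl 6β-hydroxy-3α,19-bis(3-methylbutanoyloxy)labda-8,13E-dien-15-oate, via deconjugated 6-ketone 29 (not isolated)
Conditions: NaBH4, EtOH/THF, 0 °C to rt
Reagents that add atoms: none
Why: Reductive deconjugation of a dienol acetate with NaBH4 (the classical entry to homoallylic alcohols from steroidal dienol acetates): ethanolysis of the enol ester frees the dienolate, kinetic protonation at C7 gives the 8-en-6-one, and this is reduced at once from the α face, the β face being screened by the axial C20 methyl and C19 methylene groups, which sets the 6β-hydroxyl while the hindered isovalerates and the conjugated allyl ester should survive.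

**Step 20**
Reactants: 30 allyl ester
Product: 31 6β-hydroxy-3α,19-bis(3-methylbutanoyloxy)labda-8,13E-dien-15-oic acid (CNP0333611.1)
Conditions: Pd(PPh3)4 (cat.), morpholine, THF, rt; then dilute citric acid
Reagents that add atoms: none
Why: Tsuji–Trost deallylation: zerovalent palladium ionises the allyl ester to a π-allyl complex that is captured by morpholine, a neutral process that leaves the two isovalerates, the homoallylic alcohol and both remaining alkenes untouched.

**Compound list**

1 | (2E,6E,10E)-geranylgeraniol | CC(C)=CCC/C(C)=C/CC/C(C)=C/CC/C(C)=C/CO | starting material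
2 | 4-methoxybenzyl chloride | COc1ccc(CCl)cc1 | starting material
3 | 1-methoxy-4-({[(2E,6E,10E)-3,7,11,15-tetramethylhexadeca-2,6,10,14-tetraen-1-yl]oxy}methyl)benzene | COc1ccc(COC/C=C(C)/CC/C=C(C)/CC/C=C(C)/CCC=C(C)C)cc1 | intermediate
4 | (6E,10E,14E)-3-bromo-16-[(4-methoxybenzyl)oxy]-2,6,10,14-tetramethylhexadeca-6,10,14-trien-2-ol (racemic at C3) | COc1ccc(COC/C=C(C)/CC/C=C(C)/CC/C=C(C)/CCC(Br)C(C)(C)O)cc1 | intermediate
5 | 2,2-dimethyl-3-{(3E,7E,11E)-13-[(4-methoxybenzyl)oxy]-3,7,11-trimethyltrideca-3,7,11-trien-1-yl}oxirane (racemic) | COc1ccc(COC/C=C(C)/CC/C=C(C)/CC/C=C(C)/CCC2OC2(C)C)cc1 | intermediate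
6 | (4E,8E,12E)-14-[(4-methoxybenzyl)oxy]-4,8,12-trimethyltetradeca-4,8,12-trienal | COc1ccc(COC/C=C(C)/CC/C=C(C)/CC/C=C(C)/CCC=O)cc1 | intermediate
7 | ethyltriphenylphosphonium bromide | CC[P+](c1ccccc1)(c1ccccc1)c1ccccc1.[Br-] | starting material
8 | paraformaldehyde (used as formaldehyde) | C=O | starting material
9 | (6E,10E,14E)-16-[(4-methoxybenzyl)oxy]-6,10,14-trimethyl-2-(triphenylphosphonio)hexadeca-6,10,14-trien-3-olate as LiBr adduct (diastereomer mixture at C2 and C3) | COc1ccc(COC/C=C(C)/CC/C=C(C)/CC/C=C(C)/CCC([O-])C(C)[P+](c2ccccc2)(c2ccccc2)c2ccccc2)cc1.[Li+].[Br-] | intermediate (not isolated)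
10 | lithium (6E,10E,14E)-16-[(4-methoxybenzyl)oxy]-6,10,14-trimethyl-2-(triphenylphosphoranylidene)hexadeca-6,10,14-trien-3-olate (racemic at C3) | COc1ccc(COC/C=C(C)/CC/C=C(C)/CC/C=C(C)/CCC([O-])C(C)=P(c2ccccc2)(c2ccccc2)c2ccccc2)cc1.[Li+] | intermediate (not isolated)
11 | (2Z,6E,10E,14E)-16-[(4-methoxybenzyl)oxy]-2,6,10,14-tetramethylhexadeca-2,6,10,14-tetraen-1-ol | COc1ccc(COC/C=C(C)/CC/C=C(C)/CC/C=C(C)/CC/C=C(C)\CO)cc1 | intermediate
12 | [(2R,3S)-3-{(3E,7E,11E)-13-[(4-methoxybenzyl)oxy]-3,7,11-trimethyltrideca-3,7,11-trien-1-yl}-2-methyloxiran-2-yl]methanol | COc1ccc(COC/C=C(C)/CC/C=C(C)/CC/C=C(C)/CC[C@@H]2O[C@]2(C)CO)cc1 | intermediate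
13 | tert-butyl(chloro)diphenylsilane | CC(C)(C)[Si](Cl)(c1ccccc1)c1ccccc1 | starting material
14 | tert-butyl{[(2R,3S)-3-{(3E,7E,11E)-13-[(4-methoxybenzyl)oxy]-3,7,11-trimethyltrideca-3,7,11-trien-1-yl}-2-methyloxiran-2-yl]methoxy}diphenylsilane | COc1ccc(COC/C=C(C)/CC/C=C(C)/CC/C=C(C)/CC[C@@H]2O[C@]2(C)CO[Si](c2ccccc2)(c2ccccc2)C(C)(C)C)cc1 | intermediate
15 | (2E,6E,10E)-13-[(2S,3R)-3-{[(tert-butyldiphenylsilyl)oxy]methyl}-3-methyloxiran-2-yl]-3,7,11-trimethyltrideca-2,6,10-trien-1-ol | OC/C=C(C)/CC/C=C(C)/CC/C=C(C)/CC[C@@H]1O[C@]1(C)CO[Si](c1ccccc1)(c1ccccc1)C(C)(C)C | intermediate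
16 | (2E,6E,10E)-13-[(2S,3R)-3-{[(tert-butyldiphenylsilyl)oxy]methyl}-3-methyloxiran-2-yl]-3,7,11-trimethyltrideca-2,6,10-trienal | O=C/C=C(C)/CC/C=C(C)/CC/C=C(C)/CC[C@@H]1O[C@]1(C)CO[Si](c1ccccc1)(c1ccccc1)C(C)(C)C | intermediate
17 | (2E,6E,10E)-13-[(2S,3R)-3-{[(tert-butyldiphenylsilyl)oxy]methyl}-3-methyloxiran-2-yl]-3,7,11-trimethyltrideca-2,6,10-trienoic acid | OC(=O)/C=C(C)/CC/C=C(C)/CC/C=C(C)/CC[C@@H]1O[C@]1(C)CO[Si](c1ccccc1)(c1ccccc1)C(C)(C)C | intermediate
18 | allyl bromide | C=CCBr | starting material
19 | allyl (2E,6E,10E)-13-[(2S,3R)-3-{[(tert-butyldiphenylsilyl)oxy]methyl}-3-methyloxiran-2-yl]-3,7,11-trimethyltrideca-2,6,10-trienoate | C=CCOC(=O)/C=C(C)/CC/C=C(C)/CC/C=C(C)/CC[C@@H]1O[C@]1(C)CO[Si](c1ccccc1)(c1ccccc1)C(C)(C)C | intermediate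
20 | allyl 19-[(tert-butyldiphenylsilyl)oxy]-3β-hydroxylabda-7,13E-dien-15-oate (5α-H, 9α-H, 10β-CH3, 4α-CH3, 4β-CH2OSi) | CC1=CC[C@H]2[C@@](C)(CO[Si](c3ccccc3)(c3ccccc3)C(C)(C)C)[C@@H](O)CC[C@]2(C)[C@H]1CC/C(C)=C/C(=O)OCC=C | intermediate
21 | allyl 19-[(tert-butyldiphenylsilyl)oxy]-3-oxolabda-7,13E-dien-15-oate | CC1=CC[C@H]2[C@@](C)(CO[Si](c3ccccc3)(c3ccccc3)C(C)(C)C)C(=O)CC[C@]2(C)[C@H]1CC/C(C)=C/C(=O)OCC=C | intermediate
22 | allyl 19-[(tert-butyldiphenylsilyl)oxy]-3α-hydroxylabda-7,13E-dien-15-oate | CC1=CC[C@H]2[C@@](C)(CO[Si](c3ccccc3)(c3ccccc3)C(C)(C)C)[C@H](O)CC[C@]2(C)[C@H]1CC/C(C)=C/C(=O)OCC=C | intermediate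
23 | allyl 3α,19-dihydroxylabda-7,13E-dien-15-oate | CC1=CC[C@H]2[C@@](C)(CO)[C@H](O)CC[C@]2(C)[C@H]1CC/C(C)=C/C(=O)OCC=C | intermediate
24 | isovaleric anhydride | CC(C)CC(=O)OC(=O)CC(C)C | starting material
25 | allyl 3α,19-bis(3-methylbutanoyloxy)labda-7,13E-dien-15-oate | CC1=CC[C@H]2[C@@](C)(COC(=O)CC(C)C)[C@H](OC(=O)CC(C)C)CC[C@]2(C)[C@H]1CC/C(C)=C/C(=O)OCC=C | intermediate
26 | allyl 3α,19-bis(3-methylbutanoyloxy)-6-oxolabda-7,13E-dien-15-oate | CC1=CC(=O)[C@H]2[C@@](C)(COC(=O)CC(C)C)[C@H](OC(=O)CC(C)C)CC[C@]2(C)[C@H]1CC/C(C)=C/C(=O)OCC=C | intermediate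
27 | isopropenyl acetate | CC(=C)OC(C)=O | starting material
28 | allyl 6-acetoxy-3α,19-bis(3-methylbutanoyloxy)labda-6,8,13E-trien-15-oate | CC1=C(CC/C(C)=C/C(=O)OCC=C)[C@@]2(C)CC[C@@H](OC(=O)CC(C)C)[C@](C)(COC(=O)CC(C)C)[C@@H]2C(OC(C)=O)=C1 | intermediate
29 | allyl 3α,19-bis(3-methylbutanoyloxy)-6-oxolabda-8,13E-dien-15-oate | CC1=C(CC/C(C)=C/C(=O)OCC=C)[C@@]2(C)CC[C@@H](OC(=O)CC(C)C)[C@](C)(COC(=O)CC(C)C)[C@@H]2C(=O)C1 | intermediate (not isolated)
30 | allyl 6β-hydroxy-3α,19-bis(3-methylbutanoyloxy)labda-8,13E-dien-15-oate | CC1=C(CC/C(C)=C/C(=O)OCC=C)[C@@]2(C)CC[C@@H](OC(=O)CC(C)C)[C@](C)(COC(=O)CC(C)C)[C@@H]2[C@H](O)C1 | intermediate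
31 | 6β-hydroxy-3α,19-bis(3-methylbutanoyloxy)labda-8,13E-dien-15-oic acid (CNP0333611.1) | CC1=C(CC/C(C)=C/C(=O)O)[C@@]2(C)CC[C@@H](OC(=O)CC(C)C)[C@](C)(COC(=O)CC(C)C)[C@@H]2[C@H](O)C1 | target

**Step count and risks**

Total step count: 20. Longest linear sequence: 20 steps (from geranylgeraniol 1).

Steps most likely to fail:

1. Step 12. What may go wrong: loss of regiocontrol in the terminating elimination. The C8 cation can shed a proton from the C17 methyl group instead of from C7, which diverts material into the 8(17)-exocyclic alkene. Fallback (sets out from 19, comes back at 20): the alkene position is fixed by a hydroxyl-directed transposition and no longer by the kinetics of proton loss. The exocyclic isomer delivered by the cyclisation of 19, allyl 19-[(tert-butyldiphenylsilyl)oxy]-3β-hydroxylabda-8(17),13E-dien-15-oate F1, is separated and oxidised at its ring allylic methylene with SeO2 (cat.)/t-BuOOH in CH2Cl2 to allyl 19-[(tert-butyldiphenylsilyl)oxy]-3β,7α-dihydroxylabda-8(17),13E-dien-15-oate F2. Mitsunobu reaction of the allylic hydroxyl (the neopentyl 3β-hydroxyl should not react) with 2-nitrobenzenesulfonyl hydrazide (PPh3, diethyl azodicarboxylate, THF, −30 °C) should give allyl 19-[(tert-butyldiphenylsilyl)oxy]-3β-hydroxy-7β-[1-(2-nitrobenzenesulfonyl)hydrazin-1-yl]labda-8(17),13E-dien-15-oate F3. On warming to rt this loses 2-nitrobenzenesulfinic acid to the monoalkyl diazene allyl 19-[(tert-butyldiphenylsilyl)oxy]-7β-diazenyl-3β-hydroxylabda-8(17),13E-dien-15-oate F4, which extrudes N2 in a retro-ene step that places hydrogen on C17 and the double bond between C7 and C8, which is 20.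

2. Step 19. What may go wrong: protonation of the dienolate at C9 instead of C7, or base-mediated return of the 8-en-6-one to conjugation before hydride arrives; either leads to the allylic 7-en-6-ol. Slow cleavage of the hindered enol acetate would also expose the isovalerates to ethoxide for longer. Fallback (sets out from 26, comes back at 30): enolisation, ketonisation and reduction are separated and kept away from base. Enone 26 is converted with t-BuMe2SiOTf/Et3N (CH2Cl2, 0 °C) into the silyl dienol ether allyl 6-[(tert-butyldimethylsilyl)oxy]-3α,19-bis(3-methylbutanoyloxy)labda-6,8,13E-trien-15-oate F5. Bu4NF buffered with excess AcOH (THF, −78 °C) cleaves the O–Si bond in the presence of a proton donor, so that C7 is protonated kinetically in a medium that never turns basic, and the 8-en-6-one 29 is isolated cold. Luche reduction (NaBH4, CeCl3·7H2O, MeOH, −40 °C) should then give 30 by the same α-face attack.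

3. Step 5. What may go wrong: incomplete α-lithiation of the betaine or its reversal to ylide and aldehyde, so that simple ethylidene olefin forms and the (Z)-purity of the hydroxymethyl terminus, on which the C19/C18 assignment depends, is eroded. Fallback (sets out from 6, comes back at 11): the (Z)-trisubstituted alkene is made by a Still–Gennari olefination of 6 with ethyl 2-[bis(2,2,2-trifluoroethoxy)phosphoryl]propanoate (KN(SiMe3)2, 18-crown-6, THF, −78 °C), which should give ethyl (2Z,6E,10E,14E)-16-[(4-methoxybenzyl)oxy]-2,6,10,14-tetramethylhexadeca-2,6,10,14-tetraenoate F6, and i-Bu2AlH (CH2Cl2, −78 °C) reduces the ester to 11.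

**Further compounds**

F1 | step 12 | allyl 19-[(tert-butyldiphenylsilyl)oxy]-3β-hydroxylabda-8(17),13E-dien-15-oate | C=C1CC[C@H]2[C@@](C)(CO[Si](c3ccccc3)(c3ccccc3)C(C)(C)C)[C@@H](O)CC[C@]2(C)[C@H]1CC/C(C)=C/C(=O)OCC=C
F2 | step 12 | allyl 19-[(tert-butyldiphenylsilyl)oxy]-3β,7α-dihydroxylabda-8(17),13E-dien-15-oate | C=C1[C@H](O)C[C@H]2[C@@](C)(CO[Si](c3ccccc3)(c3ccccc3)C(C)(C)C)[C@@H](O)CC[C@]2(C)[C@H]1CC/C(C)=C/C(=O)OCC=C
F3 | step 12 | allyl 19-[(tert-butyldiphenylsilyl)oxy]-3β-hydroxy-7β-[1-(2-nitrobenzenesulfonyl)hydrazin-1-yl]labda-8(17),13E-dien-15-oate (not isolated) | C=C1[C@@H](N(N)S(=O)(=O)c3ccccc3[N+](=O)[O-])C[C@H]2[C@@](C)(CO[Si](c3ccccc3)(c3ccccc3)C(C)(C)C)[C@@H](O)CC[C@]2(C)[C@H]1CC/C(C)=C/C(=O)OCC=C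
F4 | step 12 | allyl 19-[(tert-butyldiphenylsilyl)oxy]-7β-diazenyl-3β-hydroxylabda-8(17),13E-dien-15-oate (not isolated) | C=C1[C@@H](N=N)C[C@H]2[C@@](C)(CO[Si](c3ccccc3)(c3ccccc3)C(C)(C)C)[C@@H](O)CC[C@]2(C)[C@H]1CC/C(C)=C/C(=O)OCC=C
F5 | step 19 | allyl 6-[(tert-butyldimethylsilyl)oxy]-3α,19-bis(3-methylbutanoyloxy)labda-6,8,13E-trien-15-oate | CC1=C(CC/C(C)=C/C(=O)OCC=C)[C@@]2(C)CC[C@@H](OC(=O)CC(C)C)[C@](C)(COC(=O)CC(C)C)[C@@H]2C(O[Si](C)(C)C(C)(C)C)=C1
F6 | step 5 | ethyl (2Z,6E,10E,14E)-16-[(4-methoxybenzyl)oxy]-2,6,10,14-tetramethylhexadeca-2,6,10,14-tetraenoate | COc1ccc(COC/C=C(C)/CC/C=C(C)/CC/C=C(C)/CC/C=C(C)\C(=O)OCC)cc1
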